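## Structural features

The target is a spiro[5.5]undecane in which ring A (C1 to C6) and ring B (C6 to C11) share only the quaternary carbon C6. Ring A carries the exocyclic methylene on C1, a secondary hydroxyl on C3, a secondary bromide on C4 and the gem-dimethyl carbon C5, so C5 and C6 are two adjacent fully substituted carbons; ring B carries a tertiary chloride with a methyl group on C9 and a secondary bromide on C10. The stereocentres form two contiguous pairs, C3/C4 (cis bromohydrin, 3R,4S) and C9/C10 (trans bromochloride, 9R,10R), which communicate only through C6 (S), and C6 is stereogenic solely because the C7-C8 arm and the C11-C10 arm of ring B differ. Fragile groups are the tertiary chloride and the two secondary bromides (elimination with base, ionisation with Lewis acids, reduction by metals), the 1,1-disubstituted alkene (acid adds HX or moves it into the ring) and the bromohydrin. The real difficulties are the C5-C6 bond between two quaternary carbons, the lack of any element near C4 that could direct its bromination, and the fact that the C10 bromine stands cis to C1: C5 takes the equatorial site on ring B, C1 is therefore axial, and an electrophile adding to a C9-C10 alkene is expected to enter on the other face. The key step exploits that C1 to C5 of ring A form a 5,5-dimethyl-1,3-dioxygenated chain tied at both ends to C6, and that ring B can be kept symmetrical with a masked carbonyl at C9, so ring A is annulated onto an achiral ester and chirality is introduced afterwards by a reagent.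

## Logic of the disconnections

22 to 19. No skeletal bond is cut; the exocyclic alkene is traced to a C1=C2 alkene bearing a hydroxyl on the exocyclic carbon. The reason is that an exocyclic alkene cannot be made by dienolate chemistry once C4 carries bromine, because the C4 hydrogen is then the most acidic one. A sigmatropic 1,3-transposition places the alkene under neutral conditions. The demand is that the primary allylic hydroxyl of 19 reacts in preference to the hindered secondary one.

19 to 18 to 16. The C3-H bond and the C4-Br bond are cut. In the conjugated enone 16, C4 is the only enolisable position next to the C3 carbonyl (C2 is vinylic), so the bromine goes to C4 without a regiochemical question, and hydride delivery to the bromo ketone gives the cis bromohydrin. Two stereocentres are removed. The demands are face selection at C4, for which the substrate offers little bias, and hydride attack anti to the axial C5 methyl.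

16 to 14. The bond from C1 to the exocyclic carbon is cut. In 14 the two carbonyls of the dione are differentiated (C1 ketone, C3 enol ether), so a carbon nucleophile adds at C1 and acid transposes the enone. This returns ring A to the oxidation pattern that the annulation delivers. The demand is an organometal that adds to the hindered C1 carbonyl without eliminating the ring B halides.

14 to 13 to 12 to 11. The C9-Cl and C10-Br bonds are cut back to an epoxide and then to the C9=C10 alkene. Direct bromochlorination is avoided because bromonium formation is expected anti to the axial C1, which would place the C10 bromine on the wrong face. Instead the bromine arrives as a nucleophile, anti to an epoxide oxygen that was itself placed anti to C1, and chloride then replaces that oxygen with retention through a bromonium ion. All ring B stereochemistry is thereby derived stereospecifically from one alkene. The sequence is run on the vinylogous ester, where the atom held under ring B is a carbonyl oxygen and not a carbon substituent. The demands are epoxidation anti to C1, substitution at C10 and not ionisation at C9, and bromine participation in the chlorination.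

11 to 10 to 8. The C9-CH3 bond is cut and the C9=C10 alkene is traced to one of two enantiotopic enolates of a symmetrical ketone. C6 becomes stereogenic when the arms of ring B are made different, so 8 is achiral. The desymmetrisation is placed at the vinylogous ester stage because 8 has no other kinetically acidic hydrogen; an enone in ring A would compete. The demand is that the chiral base distinguishes the C8 and C10 hydrogens.

8 to 7 to 6. Only functional groups change: the C9 carbonyl is unmasked and the C3 oxygen is an enol ether. The demands are enol ether formation at the less hindered C3 carbonyl and removal of the thioketal without hydrolysis of the vinylogous ester.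

6 to 3 and 4. The C5-C6 and C1-C2 bonds are cut. The ester carbon becomes C1, the enone brings C2 to C5 with the gem-dimethyl group already on its electrophilic carbon, and the congested bond is made on achiral material where only conversion matters. The demand is conjugate addition between two fully substituted carbons. The C9 mask must also survive TiCl4, which an O,O-ketal would not, because it would ionise and be attacked by 3; hence the dithiolane.

3 to 2 to 1. The O-Si bond and the C-S bonds are cut, leading to a commercial keto ester.

## Other disconnections considered

Alternative 1: The cut is C6-C7 of ring B, traced by a cationic rearrangement to the cyclopropane-containing terpene A1. In the forward step a strong protic acid protonates the alkene of A1, the cyclopropylcarbinyl cation opens and a 1,2-shift closes the spiro ring to give diene A2. In its favour, one step from an abundant enantiopure hydrocarbon would deliver all fifteen carbons, both rings, the C5/C6 quaternary pair and a configured C6. On step economy to the skeleton and on the C5-C6 problem it is better than the chosen plan. Against it here, A2 has no heteroatom and two trisubstituted alkenes of similar reactivity. The C3 oxygen would have to come from an allylic oxidation of ring A in competition with the allylic positions of ring B. The cationic manifold can also give ring-expanded and isomeric products. Only one enantiomer of A1 is abundant, so the absolute configuration cannot be chosen. The exocyclic carbon is fixed as a methyl group, so the exocyclic alkene would need a deconjugation in the presence of the C4 bromide. In comparison, A2 offers the skeleton without handles whereas 6 offers oxygen at C1, C3 and C9; the mechanism is a rearrangement under acid against a polar two-bond annulation on symmetrical material; the late problems at C4 and C9/C10 are the same in both, and after refunctionalisation the step counts should be about equal.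

Alternative 2: The cut is C10-C11 together with C5-C6, leading to the aldehyde A3. In the forward step a Lewis acid activates the aldehyde, the 1,1-disubstituted alkene closes ring B, and the C6 cation is quenched by ring-expanding migration of C5 to give the hydroxy ketone A4. In its favour, the quaternary pair is made by an intramolecular 1,2-shift, which is a better answer to the C5-C6 problem than an intermolecular Michael addition, and C6 is set under substrate control, which is equal or better than a stoichiometric chiral base. Against it here, A4 has hydrogen at C9 and hydroxyl at C10, so the C9=C10 alkene would have to be made by a regioselective dehydration that destroys the stereocentre which steered the cascade. C3 is not oxidised, so oxygen would have to be moved around ring A. The hindered C1 ketone must be olefinated late, and A3 needs a linear synthesis with its own quaternary carbinol. In comparison, the structure is better at C5/C6 and worse in the oxidation pattern of ring A, the mechanism is a cation cascade against an anionic annulation, and the step count is expected to be higher.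

Alternative 3: The cut is C6-C7 together with C10-C11, leading to the formyl vinylogous ester A5 and the enone A6. In the forward step a chiral amine-thiourea catalyst mediates Michael addition of A5 through C6, and aldol condensation of the ketone methyl with the formyl carbon closes ring B to give A7. In its favour, ring A comes from a commercial dione with the gem-dimethyl group and both oxygens in place, the acceptor is unhindered, and C6 is set catalytically during C-C bond formation. The enone of A7 would give the C9/C10 enolate regiospecifically by conjugate reduction, so A7 would join the chosen route at triflate 10. On step economy and on the use of a catalytic instead of a stoichiometric chiral reagent it is the equal or the better of the chosen plan. Against it here, the nucleophilic carbon C6 is neopentyl and becomes quaternary in the enantiodetermining step, which is the uncertain point for this catalyst class, and the formyl group can be lost by retro-Claisen cleavage. The chosen plan separates the two problems: the congested bond is made on achiral material, and the enantioselection is an enolisation of an unhindered ketone. Beyond A7 and 10 the two plans are identical in structure and face the same late problems.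

Key step: step 3

Assumption: the sense of enantiotopic deprotonation of 8 by the (R,R)-amide is taken to parallel that of 4-tert-butylcyclohexanone, with C5 in the place of the equatorial tert-butyl group; if the sense proves opposite, the (S,S)-amide is used without other change.

Locants in the names below follow the atom numbering defined under "Structural features". The descriptor at C6 changes between R and S along the route because substituent priorities change; the geometry at C6 is not altered.

## Route

Step 1
Reactants: 1 ethyl 4-oxocyclohexane-1-carboxylate
Product: 2 ethyl 1,4-dithiaspiro[4.5]decane-8-carboxylate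
Conditions: HSCH2CH2SH, BF3·OEt2 (cat.), CH2Cl2, 0 °C to rt
Reagents that add atoms: ethane-1,2-dithiol, SCCS
Why: Lewis-acid-catalysed dithioketalisation of an unhindered ketone leaves the ester untouched, and the dithiolane, unlike an O,O-ketal, is not ionised by TiCl4 in step 3.

Step 2
Reactants: 2 ethyl 1,4-dithiaspiro[4.5]decane-8-carboxylate
Product: 3 [(1,4-dithiaspiro[4.5]decan-8-ylidene)(ethoxy)methoxy]trimethylsilane (ethyl trimethylsilyl ketene acetal of 2)
Conditions: LiN(i-Pr)2, Me3SiCl (present from the start), THF, -78 °C to rt
Reagents that add atoms: chlorotrimethylsilane, C[Si](C)(C)Cl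
Why: Ester enolisation with in situ O-silylation (ketene silyl acetal formation); the alpha carbon is tertiary and the ring is symmetrical, so a single ketene acetal without geometric isomers should form.

Step 3
Reactants: 3 ethyl trimethylsilyl ketene acetal of 2; 4 mesityl oxide (4-methylpent-3-en-2-one)
Product: 6 5,5-dimethylspiro[5.5]undecane-1,3,9-trione with the C9 carbonyl masked as its 1,3-dithiolane (achiral), via keto ester 5 (not isolated)
Conditions: TiCl4 (1 equiv, 4 pre-complexed), CH2Cl2, -78 °C; aq. K2CO3 work-up; then KOt-Bu, THF, 0 °C to rt; aq. HCl to pH 3
Reagents that add atoms: none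
Why: TiCl4 binds the carbonyl oxygen of 4 and polarises the enone so that the tetrasubstituted carbon of 3 (C6) attacks the beta carbon (C5) through an open transition state, and silyl transfer to chloride leaves a titanium enolate that gives keto ester 5 on work-up. The closest known reaction type is the TiCl4-mediated Mukaiyama-Michael addition of ketene silyl acetals to beta,beta-disubstituted enones, one of the few intermolecular ways of joining two fully substituted carbons. KOt-Bu then forms the methyl ketone enolate (the C4 methylene enolate could only close a four-membered ring and reverts), which acylates at the ester carbon in a Claisen condensation, 6-(enolendo)-exo-trig, forming C1-C2 and closing ring A. The closure is pulled forward by irreversible deprotonation of the 1,3-dione and helped by the gem-dialkyl effect of C5 and C6. No stereocentre is formed, since 6 keeps the mirror plane through C6 and C9. The step needs 1,4- over 1,2-addition, which activation at oxygen and the shielding of the ketone carbon should secure, and it needs a C9 mask that is inert to TiCl4, which the dithiolane provides.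

Step 4
Reactants: 6 dithiolane-masked spiro trione
Product: 7 5,5-dimethyl-3-(2-methylpropoxy)spiro[5.5]undec-2-ene-1,9-dione with the C9 carbonyl masked as its 1,3-dithiolane (achiral)
Conditions: i-BuOH, TsOH·H2O (cat.), toluene, reflux, azeotropic removal of water
Reagents that add atoms: 2-methylpropan-1-ol, CC(C)CO
Why: Acid-catalysed enol etherification of a cyclic 1,3-dione (vinylogous ester formation); the alcohol should add at the C3 carbonyl and not at C1, which is shielded by the adjacent quaternary C6 and C5, and the thioketal is stable to acid.

Step 5
Reactants: 7 dithiolane-masked vinylogous ester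
Product: 8 5,5-dimethyl-3-(2-methylpropoxy)spiro[5.5]undec-2-ene-1,9-dione (achiral)
Conditions: MeI, CaCO3, MeCN-H2O, 45 °C
Reagents that add atoms: water, O
Why: S-Alkylative hydrolysis of a dithioketal: S-methylation turns sulfur into a leaving group and water delivers the carbonyl oxygen under buffered, near-neutral conditions that a vinylogous ester should tolerate.

Step 6
Reactants: 8 vinylogous ester ketone
Product: 10 (6R)-5,5-dimethyl-3-(2-methylpropoxy)-1-oxospiro[5.5]undeca-2,9-dien-9-yl trifluoromethanesulfonate, via lithium enolate 9 (not isolated)
Conditions: (R,R)-bis(1-phenylethyl)amine·HCl, n-BuLi (2 equiv), THF (gives the lithium amide and LiCl); 8, -78 °C; then N-(5-chloropyridin-2-yl)-bis(trifluoromethanesulfonyl)imide, -78 to -20 °C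
Reagents that add atoms: N-(5-chloropyridin-2-yl)-bis(trifluoromethanesulfonyl)imide, FC(F)(F)S(=O)(=O)N(c1ccc(Cl)cn1)S(=O)(=O)C(F)(F)F
Why: Enantiotopic deprotonation of a 4,4-disubstituted cyclohexanone by a chiral lithium amide with O-sulfonylation of the enolate; C6 is set because the amide removes the axial C10 hydrogen and not its C8 counterpart in the chair with C5 equatorial, LiCl-containing aggregates being used to keep selectivity high under external quench. The vinylogous ester has no alpha' hydrogen and its gamma hydrogens are kinetically inert, so no second enolate competes.

Step 7
Reactants: 10 (6R)-enol triflate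
Product: 11 (6R)-5,5,9-trimethyl-3-(2-methylpropoxy)spiro[5.5]undeca-2,9-dien-1-one
Conditions: MeZnCl, Pd(PPh3)4 (cat.), THF, 0 °C to rt
Reagents that add atoms: methylzinc chloride, C[Zn]Cl
Why: Negishi coupling of an alkenyl triflate; the organozinc does not add to the vinylogous ester carbonyl, and the stereocentre is not involved.

Step 8
Reactants: 11 (6R)-methyl diene
Product: 12 (6R,9R,10S)-9,10-epoxy-5,5,9-trimethyl-3-(2-methylpropoxy)spiro[5.5]undec-2-en-1-one (epoxide oxygen cis to C5)
Conditions: m-CPBA (1.05 equiv), NaHCO3, CH2Cl2, 0 °C
Reagents that add atoms: 3-chloroperoxybenzoic acid, OOC(=O)c1cccc(Cl)c1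
Why: Peracid epoxidation of the electron-rich trisubstituted alkene in preference to the push-pull alkene of the vinylogous ester; C5 occupies the equatorial site on ring B, C1 and its carbonyl oxygen are axial and cover one face, so the oxygen should be delivered anti to C1, which sets C9 and C10.

Step 9
Reactants: 12 (6R,9R,10S)-epoxide
Product: 13 (6R,9R,10R)-10-bromo-9-hydroxy-5,5,9-trimethyl-3-(2-methylpropoxy)spiro[5.5]undec-2-en-1-one (Br cis to C1, OH cis to C5)
Conditions: Li2NiBr4, THF, 0 °C to rt; pH 7 phosphate buffer
Reagents that add atoms: dilithium tetrabromonickelate, [Li+].[Li+].[Ni+2].[Br-].[Br-].[Br-].[Br-]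
Why: Nucleophilic opening of a trisubstituted epoxide by soft bromide at the secondary carbon with inversion; attack at C10 is also the trans-diaxial mode in the chair with C5 equatorial, so regiochemistry and stereochemistry reinforce each other and the bromine arrives on the face cis to C1 that an electrophile would avoid.

Step 10
Reactants: 13 (6R,9R,10R)-bromohydrin
Product: 14 (6R,9R,10R)-10-bromo-9-chloro-5,5,9-trimethyl-3-(2-methylpropoxy)spiro[5.5]undec-2-en-1-one
Conditions: SOCl2, CH2Cl2, 0 °C
Reagents that add atoms: thionyl chloride, ClS(Cl)=O
Why: Conversion of a tertiary alcohol into the chloride via its chlorosulfite with neighbouring-group participation: the antiperiplanar C10 bromine displaces the leaving group to give a bromonium ion, which chloride opens at the tertiary carbon C9 from the face the oxygen left, so C9 is substituted with net retention and the trans bromochloride results.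

Step 11
Reactants: 14 (6R,9R,10R)-bromochloro vinylogous ester
Product: 16 (6R,9R,10R)-10-bromo-9-chloro-1-(hydroxymethyl)-5,5,9-trimethylspiro[5.5]undec-1-en-3-one, via tertiary alcohol 15 (not isolated)
Conditions: Bu3SnCH2OCH(Me)OEt, n-BuLi, THF, -78 °C; CeCl3, -78 °C; 14, -78 to -40 °C; then 1 M HCl, THF, rt
Reagents that add atoms: (1-ethoxyethoxy)methyllithium, [Li]COC(C)OCC; water, O
Why: Stork-Danheiser transposition: the weakly basic organocerium reagent adds 1,2 to the hindered C1 carbonyl without eliminating the ring B halides, and aqueous acid ionises the tertiary allylic alcohol, hydrolyses the enol ether to the C3 ketone and cleaves the acetal, leaving the C1=C2 enone with the exocyclic carbon as CH2OH; no stereocentre is formed.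

Step 12
Reactants: 16 (6R,9R,10R)-hydroxymethyl enone
Product: 18 (4S,6S,9R,10R)-4,10-dibromo-9-chloro-1-(hydroxymethyl)-5,5,9-trimethylspiro[5.5]undec-1-en-3-one (C4 bromine cis to C11), via bis-silyl dienol ether 17 (not isolated)
Conditions: LiN(i-Pr)2 (2.2 equiv), Me3SiCl (2.5 equiv), THF, -78 °C; then NBS, THF, -78 °C; dilute aq. HCl work-up
Reagents that add atoms: N-bromosuccinimide, O=C1CCC(=O)N1Br
Why: Kinetic alpha' enolisation of the conjugated enone with in situ silylation (the hydroxyl is silylated as well), then bromination of the cross-conjugated silyl dienol ether; C4 is the only enolisable position, so the regiochemistry is fixed. C4 is set by the face on which NBS attacks; the substrate offers no reliable bias, so both epimers are expected and the one with bromine cis to C11 is taken on after separation.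

Step 13
Reactants: 18 (4S,6S,9R,10R)-bromo enone
Product: 19 (3R,4S,6S,9R,10R)-4,10-dibromo-9-chloro-1-(hydroxymethyl)-5,5,9-trimethylspiro[5.5]undec-1-en-3-ol (C3 hydroxyl cis to C4 bromine)
Conditions: i-Bu2AlH (3.5 equiv), THF, -78 °C; aq. sodium potassium tartrate
Reagents that add atoms: none
Why: 1,2-Reduction of an alpha-bromo enone by an aluminium hydride; the axial trajectory at C3 is blocked by the syn-axial methyl group on C5, so hydride should enter equatorially and give the axial alcohol, cis to the equatorial C4 bromine, which sets C3.

Step 14
Reactants: 19 (3R,4S,6S,9R,10R)-diol
Product: 22 (3R,4S,6S,9R,10R)-4,10-dibromo-9-chloro-5,5,9-trimethyl-1-methylidenespiro[5.5]undecan-3-ol (target), via sulfonylhydrazine 20 (not isolated), via allylic diazene 21 (not isolated)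
Conditions: 2-O2NC6H4SO2NHNH2, PPh3, EtO2CN=NCO2Et, THF, -30 °C to rt
Reagents that add atoms: none
Why: Mitsunobu N-alkylation of the sulfonylhydrazide by the primary allylic alcohol, loss of sulfinic acid and retro-ene loss of N2 from the allylic diazene (reductive 1,3-transposition of an allylic alcohol); hydrogen is delivered to C2 and the alkene moves to the exocyclic position under neutral conditions that spare the halides. The hindered secondary C3 hydroxyl should react far more slowly, and no stereocentre is formed or touched.

## Compound list

1 | ethyl 4-oxocyclohexane-1-carboxylate | CCOC(=O)C1CCC(=O)CC1 | starting material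
2 | ethyl 1,4-dithiaspiro[4.5]decane-8-carboxylate | CCOC(=O)C1CCC2(CC1)SCCS2 | intermediate
3 | [(1,4-dithiaspiro[4.5]decan-8-ylidene)(ethoxy)methoxy]trimethylsilane | CCOC(O[Si](C)(C)C)=C1CCC2(CC1)SCCS2 | intermediate
4 | mesityl oxide (4-methylpent-3-en-2-one) | CC(C)=CC(C)=O | starting material
5 | ethyl 8-(2-methyl-4-oxopentan-2-yl)-1,4-dithiaspiro[4.5]decane-8-carboxylate (keto ester) | CCOC(=O)C1(CCC2(CC1)SCCS2)C(C)(C)CC(C)=O | intermediate (not isolated)
6 | 5,5-dimethylspiro[5.5]undecane-1,3,9-trione, C9 carbonyl as 1,3-dithiolane (achiral) | O=C1CC(=O)CC(C)(C)C12CCC3(CC2)SCCS3 | intermediate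
7 | 5,5-dimethyl-3-(2-methylpropoxy)spiro[5.5]undec-2-ene-1,9-dione, C9 carbonyl as 1,3-dithiolane (achiral) | O=C1C=C(OCC(C)C)CC(C)(C)C12CCC3(CC2)SCCS3 | intermediate
8 | 5,5-dimethyl-3-(2-methylpropoxy)spiro[5.5]undec-2-ene-1,9-dione (achiral) | O=C1C=C(OCC(C)C)CC(C)(C)C12CCC(=O)CC2 | intermediate
9 | lithium (6R)-5,5-dimethyl-3-(2-methylpropoxy)-1-oxospiro[5.5]undeca-2,9-dien-9-olate | O=C1C=C(OCC(C)C)CC(C)(C)[C@]12CCC([O-])=CC2.[Li+] | intermediate (not isolated)
10 | (6R)-5,5-dimethyl-3-(2-methylpropoxy)-1-oxospiro[5.5]undeca-2,9-dien-9-yl trifluoromethanesulfonate | O=C1C=C(OCC(C)C)CC(C)(C)[C@]12CCC(OS(=O)(=O)C(F)(F)F)=CC2 | intermediate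
11 | (6R)-5,5,9-trimethyl-3-(2-methylpropoxy)spiro[5.5]undeca-2,9-dien-1-one | O=C1C=C(OCC(C)C)CC(C)(C)[C@]12CCC(C)=CC2 | intermediate
12 | (6R,9R,10S)-9,10-epoxy-5,5,9-trimethyl-3-(2-methylpropoxy)spiro[5.5]undec-2-en-1-one | O=C1C=C(OCC(C)C)CC(C)(C)[C@]12CC[C@@]3(C)O[C@H]3C2 | intermediate
13 | (6R,9R,10R)-10-bromo-9-hydroxy-5,5,9-trimethyl-3-(2-methylpropoxy)spiro[5.5]undec-2-en-1-one | O=C1C=C(OCC(C)C)CC(C)(C)[C@]12CC[C@@](C)(O)[C@H](Br)C2 | intermediate
14 | (6R,9R,10R)-10-bromo-9-chloro-5,5,9-trimethyl-3-(2-methylpropoxy)spiro[5.5]undec-2-en-1-one | O=C1C=C(OCC(C)C)CC(C)(C)[C@]12CC[C@@](C)(Cl)[C@H](Br)C2 | intermediate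
15 | (6R,9R,10R)-10-bromo-9-chloro-1-[(1-ethoxyethoxy)methyl]-5,5,9-trimethyl-3-(2-methylpropoxy)spiro[5.5]undec-2-en-1-ol (mixture at C1 and at the acetal carbon) | CCOC(C)OCC1(O)C=C(OCC(C)C)CC(C)(C)[C@]12CC[C@@](C)(Cl)[C@H](Br)C2 | intermediate (not isolated)
16 | (6R,9R,10R)-10-bromo-9-chloro-1-(hydroxymethyl)-5,5,9-trimethylspiro[5.5]undec-1-en-3-one | OCC1=CC(=O)CC(C)(C)[C@]12CC[C@@](C)(Cl)[C@H](Br)C2 | intermediate
17 | (6R,9R,10R)-10-bromo-9-chloro-5,5,9-trimethyl-3-(trimethylsilyloxy)-1-[(trimethylsilyloxy)methyl]spiro[5.5]undeca-1,3-diene | C[Si](C)(C)OCC1=CC(O[Si](C)(C)C)=CC(C)(C)[C@]12CC[C@@](C)(Cl)[C@H](Br)C2 | intermediate (not isolated)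
18 | (4S,6S,9R,10R)-4,10-dibromo-9-chloro-1-(hydroxymethyl)-5,5,9-trimethylspiro[5.5]undec-1-en-3-one | OCC1=CC(=O)[C@@H](Br)C(C)(C)[C@]12CC[C@@](C)(Cl)[C@H](Br)C2 | intermediate
19 | (3R,4S,6S,9R,10R)-4,10-dibromo-9-chloro-1-(hydroxymethyl)-5,5,9-trimethylspiro[5.5]undec-1-en-3-ol | OCC1=C[C@@H](O)[C@@H](Br)C(C)(C)[C@]12CC[C@@](C)(Cl)[C@H](Br)C2 | intermediate
20 | N-{[(3R,4S,6S,9R,10R)-4,10-dibromo-9-chloro-3-hydroxy-5,5,9-trimethylspiro[5.5]undec-1-en-1-yl]methyl}-2-nitrobenzenesulfonohydrazide (alkylated at the sulfonylated nitrogen) | NN(CC1=C[C@@H](O)[C@@H](Br)C(C)(C)[C@]12CC[C@@](C)(Cl)[C@H](Br)C2)S(=O)(=O)c1ccccc1[N+](=O)[O-] | intermediate (not isolated)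
21 | {[(3R,4S,6S,9R,10R)-4,10-dibromo-9-chloro-3-hydroxy-5,5,9-trimethylspiro[5.5]undec-1-en-1-yl]methyl}diazene | N=NCC1=C[C@@H](O)[C@@H](Br)C(C)(C)[C@]12CC[C@@](C)(Cl)[C@H](Br)C2 | intermediate (not isolated)
22 | (3R,4S,6S,9R,10R)-4,10-dibromo-9-chloro-5,5,9-trimethyl-1-methylidenespiro[5.5]undecan-3-ol | C=C1C[C@@H](O)[C@@H](Br)C(C)(C)[C@]12CC[C@@](C)(Cl)[C@H](Br)C2 | target

## Step count and least certain steps

Total step count: 14. Longest linear sequence: 14 steps from 1 (the route is linear; 4 is purchased).

Step 3 (key step). The conjugate addition joins two fully substituted carbons and may stall, divert to 1,2-addition, or lose the ketene acetal by protodesilylation before the C-C bond forms. In the second stage, retro-Michael fragmentation of the adduct could compete with acylation of the neopentyl ester. The fallback keeps the same two bonds but raises the electrophilicity of the acceptor. It sets out from 3, which is added under TiCl4 to ethyl 2-acetyl-3-methylbut-2-enoate F1 (the Knoevenagel product of acetone and ethyl acetoacetate) to give the Michael adduct F2. The keto ester dianion of F2 (2 equiv of LiN(i-Pr)2) closes ring A by Claisen condensation to the ester-bearing dione F3. Saponification with aq. NaOH and acidification with warming remove the extra ester by decarboxylation, and the sequence comes back to the route at 6.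

Step 9. Substitution at C10 must take place against the axial C1 and its carbonyl oxygen and may be slow. The lithium salt could then promote ionisation at the tertiary C9, leading to rearrangement or to halide entry at the wrong carbon. The fallback replaces the epoxide by a more reactive electrophile that needs no Lewis acid. It sets out from 11, which is dihydroxylated on the same open face (OsO4 cat., N-methylmorpholine N-oxide) to the cis diol F4. This is converted with SOCl2/Et3N and then RuCl3 (cat.)/NaIO4 into the cyclic sulfate F5. LiBr opens F5 at the secondary carbon with inversion, and mild acid hydrolysis of the sulfate monoester returns to the route at 13.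

Step 12. Face selection at C4 may be poor, because the only stereocentres are remote and ring A can adopt either half-chair. The fallback gives up kinetic face selection in favour of an equilibrate-separate-recycle loop. It sets out from 16, brominates as before, and equilibrates the C4 position of the product through its enol with a catalytic amine base; C5 carries no hydrogen, so HBr cannot be lost. After chromatographic separation the fraction of the unwanted configuration is returned to the equilibration, and the material comes back to the route at 18. No new compound is involved.

Step 6. Discrimination between the enantiotopic C8 and C10 hydrogens may be incomplete, or of the opposite sense, because the axial C1 lies syn to both hydrogens and may perturb the usual transition state. The fallback makes the two arms different by catalytic reduction instead of deprotonation. It sets out from 8, which is dehydrogenated twice with 2-iodoxybenzoic acid (DMSO-toluene, 75 °C) to the achiral cross-conjugated dienone F6. Copper hydride catalysis (Cu(OAc)2, a chiral bisphosphine such as DTBM-SEGPHOS in the appropriate enantiomeric form, a hydrosilane, t-BuOH) reduces one of the two enantiotopic enone arms to give the enone F7. Conjugate reduction of F7 with Li[s-Bu3BH] at -78 °C generates enolate 9 regiospecifically, and trapping with the triflimide reagent of step 6 comes back to the route at 10.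

Step 14. The Mitsunobu activation may fail to distinguish the primary from the secondary allylic hydroxyl, or the hydrazide may be consumed unproductively, which would give transposition in the wrong direction or low conversion. The fallback delivers the hydrogen to C2 by a metal hydride instead. It sets out from 19, whose primary hydroxyl alone is acylated with methyl chloroformate and pyridine at -20 °C to the allylic carbonate F8. Palladium-catalysed formate hydrogenolysis (Pd(OAc)2, PBu3, HCO2H, Et3N, THF) transfers hydride to the more substituted allyl terminus and comes back to the route at 22.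

## Further compounds

F1 | step 3 | ethyl 2-acetyl-3-methylbut-2-enoate | CCOC(=O)C(C(C)=O)=C(C)C
F2 | step 3 | ethyl 8-[3-(ethoxycarbonyl)-2-methyl-4-oxopentan-2-yl]-1,4-dithiaspiro[4.5]decane-8-carboxylate (racemic) | CCOC(=O)C(C(C)=O)C(C)(C)C1(CCC2(CC1)SCCS2)C(=O)OCC
F3 | step 3 | ethyl 5,5-dimethyl-1,3-dioxospiro[5.5]undecane-4-carboxylate with the C9 carbon as 1,3-dithiolane (racemic) | CCOC(=O)C1C(=O)CC(=O)C2(CCC3(CC2)SCCS3)C1(C)C
F4 | step 9 | (6R,9R,10S)-9,10-dihydroxy-5,5,9-trimethyl-3-(2-methylpropoxy)spiro[5.5]undec-2-en-1-one | O=C1C=C(OCC(C)C)CC(C)(C)[C@]12CC[C@@](C)(O)[C@@H](O)C2
F5 | step 9 | cyclic sulfate of F4, (6R,9R,10S) | O=C1C=C(OCC(C)C)CC(C)(C)[C@]12CC[C@@]3(C)OS(=O)(=O)O[C@H]3C2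
F0 | step 12 | none | none
F6 | step 6 | 5,5-dimethyl-3-(2-methylpropoxy)spiro[5.5]undeca-2,7,10-triene-1,9-dione (achiral) | O=C1C=C(OCC(C)C)CC(C)(C)C12C=CC(=O)C=C2
F7 | step 6 | (6R)-5,5-dimethyl-3-(2-methylpropoxy)spiro[5.5]undeca-2,10-diene-1,9-dione | O=C1C=C(OCC(C)C)CC(C)(C)[C@]12CCC(=O)C=C2
F8 | step 14 | [(3R,4S,6S,9R,10R)-4,10-dibromo-9-chloro-3-hydroxy-5,5,9-trimethylspiro[5.5]undec-1-en-1-yl]methyl methyl carbonate | COC(=O)OCC1=C[C@@H](O)[C@@H](Br)C(C)(C)[C@]12CC[C@@](C)(Cl)[C@H](Br)C2
A1 | alternative 1 | (-)-thujopsene, (1aS,4aS,8aS)-2,4a,8,8-tetramethyl-1,1a,4,4a,5,6,7,8-octahydrocyclopropa[d]naphthalene | CC1=CC[C@]2(C)CCCC(C)(C)[C@@]23C[C@@H]13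
A2 | alternative 1 | spiro diene of the alpha-chamigrene type (alkenes at C1-C2 and C9-C10) | CC1=CCCC(C)(C)[C@]12CCC(C)=CC2
A3 | alternative 2 | 2-methyl-5-[2,2-dimethyl-1-(triethylsilyloxy)cyclopentyl]hex-5-enal, configured at the methyl-bearing carbon (carbinol configuration left open) | CC[Si](CC)(CC)OC1(CCCC1(C)C)C(=C)CC[C@@H](C)C=O
A4 | alternative 2 | spiro hydroxy ketone (C1 ketone, C9 methyl, C10 alcohol) | O=C1CCCC(C)(C)[C@]12CC[C@@H](C)[C@H](O)C2
A5 | alternative 3 | 2,2-dimethyl-4-(2-methylpropoxy)-6-oxocyclohex-4-ene-1-carbaldehyde (racemic, enolisable) | O=CC1C(=O)C=C(OCC(C)C)CC1(C)C
A6 | alternative 3 | methyl vinyl ketone (but-3-en-2-one) | C=CC(C)=O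
A7 | alternative 3 | spiro vinylogous ester enone (C9 ketone, C10-C11 alkene) | O=C1C=C(OCC(C)C)CC(C)(C)[C@]12CCC(=O)C=C2
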